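**Plan**
- Retrosynthesis: the phenol is masked as a silyl ether and the C4 carbinol is taken back to a ketone. The bicycle is then cut in one retro-[5+2] at C1–C7 (allyl bridgehead to the methyl-bearing carbon) and C5–C6 (methoxy bridgehead to the benzylic carbon).
- The feature that allows this: C1–C5 with the C8 carbonyl bridge are the six carbons of an oxidised benzene ring, a 2-allyl-4,5,6-trimethoxyphenoxonium ion whose pentadienyl cation is spanned by the C=O. C6–C7 with trans aryl and methyl groups is (E)-isoeugenol.
- Forward: cation precursor 7 is made from 2,3,4-trimethoxybenzaldehyde (Dakin oxidation, O-allylation, Claisen rearrangement, oxidative ketalisation); (E)-isoeugenol is silylated.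
- One cationic [5+2] cycloaddition under a chiral Brønsted acid then closes the five- and seven-membered rings of the bicyclo[3.2.1]octene onto the existing six-membered ring; Luche reduction and desilylation finish the route.
- Stereochemistry: C6/C7 trans from the (E)-alkene, aryl endo from the compact transition state, absolute configuration from the chiral counter-anion, C4 from hydride attack on the face away from the endo aryl group.

Key step: step 6

Remark on numbering: all bicyclic compounds are numbered as the target is (C1 allyl bridgehead, C2=C3, C4, C5 methoxy bridgehead, C6 aryl carbon, C7 methyl carbon, C8 bridging carbonyl), also where systematic rules would number a dione the other way round.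
Remark on the catalyst: the sense of induction of the chiral acid cannot be derived from first principles; the antipode that furnishes the (1R,5S,6S,7R) cycloadduct is the one to use.

**Step 1**
Reactants: 1 2,3,4-trimethoxybenzaldehyde
Product: 3 2,3,4-trimethoxyphenol, via 2,3,4-trimethoxyphenyl formate 2 (not isolated)
Conditions: 30% aq. H2O2, cat. H2SO4, MeOH, rt
Reagents that add atoms: hydrogen peroxide, OO
Why: Dakin oxidation: the hydroperoxide adduct of the electron-rich aldehyde rearranges by aryl migration to formate 2, which methanol cleaves to the phenol.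

**Step 2**
Reactants: 3 2,3,4-trimethoxyphenol
Product: 4 1,2,3-trimethoxy-4-(prop-2-en-1-yloxy)benzene
Conditions: allyl bromide, K2CO3, acetone, reflux
Reagents that add atoms: allyl bromide, C=CCBr
Why: Williamson ether synthesis: the phenoxide displaces bromide from allyl bromide in an SN2 reaction.

**Step 3**
Reactants: 4 1,2,3-trimethoxy-4-(prop-2-en-1-yloxy)benzene
Product: 6 6-allyl-2,3,4-trimethoxyphenol, via Claisen dienone 5 (not isolated)
Conditions: N,N-diethylaniline, 200 °C
Reagents that add atoms: none
Why: Aromatic Claisen rearrangement: the [3,3] shift can deliver the allyl group only to C6 because the other ortho position carries a methoxy group, and dienone 5 tautomerises to the phenol.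

**Step 4**
Reactants: 6 6-allyl-2,3,4-trimethoxyphenol
Product: 7 2-allyl-4,4,5,6-tetramethoxycyclohexa-2,5-dien-1-one
Conditions: PhI(OAc)2, MeOH, 0 °C
Reagents that add atoms: methanol, CO
Why: Oxidative dearomatisation with a hypervalent iodine reagent: the aryloxyiodane loses iodobenzene and methanol adds at the methoxy-bearing para carbon to give the p-quinone monoketal (an ortho adduct would ionise to the same cation in step 6).

**Step 5**
Reactants: 8 (E)-isoeugenol
Product: 9 tert-butyl{2-methoxy-4-[(1E)-prop-1-en-1-yl]phenoxy}dimethylsilane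
Conditions: TBSCl, imidazole, DMF, rt
Reagents that add atoms: tert-butyldimethylsilyl chloride, CC(C)(C)[Si](C)(C)Cl
Why: Silylation of the phenol masks the acidic, oxidisable OH but keeps the para oxygen donor that makes the styrene nucleophilic.

**Step 6**
Reactants: 7 2-allyl-4,4,5,6-tetramethoxycyclohexa-2,5-dien-1-one; 9 tert-butyl{2-methoxy-4-[(1E)-prop-1-en-1-yl]phenoxy}dimethylsilane
Product: 12 (1R,5S,6S,7R)-6-[4-(tert-butyldimethylsilyloxy)-3-methoxyphenyl]-3,5-dimethoxy-7-methyl-1-(prop-2-en-1-yl)bicyclo[3.2.1]oct-2-ene-4,8-dione, via phenoxonium cation 10 (not isolated), via dimethyl ketal 11 (not isolated)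
Conditions: 10 mol% 3,3'-bis(2,4,6-triisopropylphenyl)-1,1'-binaphthalene-2,2'-diyl N-triflylphosphoramide (C51H57F3NO5PS; antipode chosen to give 12), 3 Å MS, CH2Cl2, −78 → −40 °C; then 0.1 M HCl, THF–H2O, 0 °C
Reagents that add atoms: water, O
Why: Proposed new method: the acid protonates a ketal oxygen of 7, methanol leaves, and the phenoxonium ion 10 (a pentadienyl cation over ring carbons 2 to 6 of the dienone, spanned by the C1 carbonyl) is held as a contact ion pair by the chiral phosphoramide anion; the β-carbon of styrene 9 bonds to the allyl-bearing terminus, the developing p-siloxybenzyl cation is taken by the methoxy-bearing terminus (the β-carbon of the neighbouring enol ether), and the oxocarbenium ion so formed at C4 of the product picks up the released methanol to give ketal 11 and hands the proton back to the catalyst, before dilute acid unmasks the C4 ketone. The closest known reaction type is the achiral acid-promoted perezone-type [5+2] cycloaddition of p-quinone monoketals with (E)-propenylarenes to bicyclo[3.2.1]octenediones, and the closest known source of induction is chiral-anion control of additions and cycloadditions of oxocarbenium ions by BINOL-derived N-triflylphosphoramides; pairing the two is the untested part. One 4π + 2π event, suprafacial on both partners, closes two rings: the five-membered ring C1–C8–C5–C6–C7 by 5-exo-trig attack of the enol-ether carbon that becomes C5 on the benzylic cation, and with the same C5–C6 bond the seven-membered ring C1 to C7, which is 7-endo with respect to that enol ether. C6 and C7 keep the trans relation of the (E)-alkene, the aryl group goes endo because the electron-rich arene stacks over the cationic C3–C4–C5 part in the compact transition state, the bridgeheads C1 and C5 are fixed relative to C7 and C6 by the suprafacial closure, and the absolute sense at all four centres is set by the chiral anion, which covers one face of the flat cation. The step needs terminus selectivity (the first bond must go to the allyl-bearing carbon, which carries the largest LUMO coefficient remote from the donor methoxy groups, while the dimethoxy-ene end is the nucleophilic partner for the second bond), C- over O-capture of the benzylic cation (an O-bonded [3+2] adduct would re-ionise under the acid and drain into the C-bonded bicycle) and face selectivity (the catalyst).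

**Step 7**
Reactants: 12 (1R,5S,6S,7R)-6-[4-(tert-butyldimethylsilyloxy)-3-methoxyphenyl]-3,5-dimethoxy-7-methyl-1-(prop-2-en-1-yl)bicyclo[3.2.1]oct-2-ene-4,8-dione
Product: 13 (1R,4S,5R,6S,7R)-6-[4-(tert-butyldimethylsilyloxy)-3-methoxyphenyl]-4-hydroxy-3,5-dimethoxy-7-methyl-1-(prop-2-en-1-yl)bicyclo[3.2.1]oct-2-en-8-one
Conditions: NaBH4, CeCl3·7H2O, MeOH, −78 °C; pH 7 buffer
Reagents that add atoms: none
Why: Luche reduction should give 1,2-reduction of the C4 enone carbonyl in preference to the C8 ketone held between two quaternary bridgeheads, with hydride adding to the face of C4 turned toward the C8 bridge and away from the endo aryl group, which sets (4S) with the hydroxyl cis to the aryl group.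

**Step 8**
Reactants: 13 (1R,4S,5R,6S,7R)-6-[4-(tert-butyldimethylsilyloxy)-3-methoxyphenyl]-4-hydroxy-3,5-dimethoxy-7-methyl-1-(prop-2-en-1-yl)bicyclo[3.2.1]oct-2-en-8-one
Product: 14 (1R,4S,5R,6S,7R)-4-hydroxy-6-(4-hydroxy-3-methoxyphenyl)-3,5-dimethoxy-7-methyl-1-(prop-2-en-1-yl)bicyclo[3.2.1]oct-2-en-8-one
Conditions: Bu4NF, AcOH (1:1), THF, 0 °C
Reagents that add atoms: none
Why: Fluoride-mediated desilylation of the aryl silyl ether; the acetic acid buffer keeps phenoxide and alkoxide protonated, so the β-hydroxy ketone and the enol ether should be left alone and no stereocentre is touched.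

**Compound list**
1 | 2,3,4-trimethoxybenzaldehyde | COc1ccc(C=O)c(OC)c1OC | starting material
2 | 2,3,4-trimethoxyphenyl formate | COc1ccc(OC=O)c(OC)c1OC | intermediate (not isolated)
3 | 2,3,4-trimethoxyphenol | COc1ccc(O)c(OC)c1OC | intermediate
4 | 1,2,3-trimethoxy-4-(prop-2-en-1-yloxy)benzene | C=CCOc1ccc(OC)c(OC)c1OC | intermediate
5 | 6-allyl-2,3,4-trimethoxycyclohexa-2,4-dien-1-one (Claisen dienone; racemic, its stereocentre is lost on tautomerisation) | C=CCC1C=C(OC)C(OC)=C(OC)C1=O | intermediate (not isolated)
6 | 6-allyl-2,3,4-trimethoxyphenol | C=CCc1cc(OC)c(OC)c(OC)c1O | intermediate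
7 | 2-allyl-4,4,5,6-tetramethoxycyclohexa-2,5-dien-1-one | C=CCC1=CC(OC)(OC)C(OC)=C(OC)C1=O | intermediate
8 | (E)-isoeugenol, 2-methoxy-4-[(1E)-prop-1-en-1-yl]phenol | C/C=C/c1ccc(O)c(OC)c1 | starting material
9 | tert-butyl{2-methoxy-4-[(1E)-prop-1-en-1-yl]phenoxy}dimethylsilane | C/C=C/c1ccc(O[Si](C)(C)C(C)(C)C)c(OC)c1 | intermediate
10 | 2-allyl-4,5,6-trimethoxyphenoxonium cation (ion pair with the catalyst anion) | C=CCC1=CC(=[O+]C)C(OC)=C(OC)C1=O | intermediate (not isolated)
11 | (1R,5S,6S,7R)-6-[4-(tert-butyldimethylsilyloxy)-3-methoxyphenyl]-3,4,4,5-tetramethoxy-7-methyl-1-(prop-2-en-1-yl)bicyclo[3.2.1]oct-2-en-8-one (aryl endo, methyl exo) | C=CC[C@@]12C=C(OC)C(OC)(OC)[C@@](OC)(C1=O)[C@H](c1ccc(O[Si](C)(C)C(C)(C)C)c(OC)c1)[C@H]2C | intermediate (not isolated)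
12 | (1R,5S,6S,7R)-6-[4-(tert-butyldimethylsilyloxy)-3-methoxyphenyl]-3,5-dimethoxy-7-methyl-1-(prop-2-en-1-yl)bicyclo[3.2.1]oct-2-ene-4,8-dione (aryl endo, methyl exo) | C=CC[C@@]12C=C(OC)C(=O)[C@@](OC)(C1=O)[C@H](c1ccc(O[Si](C)(C)C(C)(C)C)c(OC)c1)[C@H]2C | intermediate
13 | (1R,4S,5R,6S,7R)-6-[4-(tert-butyldimethylsilyloxy)-3-methoxyphenyl]-4-hydroxy-3,5-dimethoxy-7-methyl-1-(prop-2-en-1-yl)bicyclo[3.2.1]oct-2-en-8-one | C=CC[C@@]12C=C(OC)[C@H](O)[C@@](OC)(C1=O)[C@H](c1ccc(O[Si](C)(C)C(C)(C)C)c(OC)c1)[C@H]2C | intermediate
14 | (1R,4S,5R,6S,7R)-4-hydroxy-6-(4-hydroxy-3-methoxyphenyl)-3,5-dimethoxy-7-methyl-1-(prop-2-en-1-yl)bicyclo[3.2.1]oct-2-en-8-one | C=CC[C@@]12C=C(OC)[C@H](O)[C@@](OC)(C1=O)[C@H](c1ccc(O)c(OC)c1)[C@H]2C | target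

**Totals**
Total step count: 8. Longest linear sequence: 7 steps (steps 1, 2, 3, 4, 6, 7, 8).

**Steps most likely to fail**

1. Step 6 (bears the label). The ion pair may discriminate the two faces of the cation poorly, the first bond may form at the methoxy-bearing terminus, or the catalyst may be silenced by O-methylation instead of being turned over by methanol. The fallback uses known chemistry and sets out from 7 and 9. The cycloaddition is run with an achiral promoter, trimethylsilyl triflate (10 mol%) in CH2Cl2 at −78 °C, the known acid-promoted [5+2] reaction of quinone monoketals with propenylarenes. This should give ketal 11 together with its mirror image, the ent-ketal F1, and after the same dilute-acid work-up dione 12 together with its mirror image, the ent-dione F2. The enantiomers are then separated by preparative HPLC on a chiral stationary phase (amylose tris(3,5-dimethylphenylcarbamate) on silica), the absolute configuration of the collected fraction is assigned, and 12 comes back to the route before step 7.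

2. Step 7. Hydride may add to the strained C8 bridging ketone in competition with the C4 enone carbonyl, or reduce the enone in the conjugate sense. The fallback sets out from 12. Both carbonyls are reduced with excess NaBH4 in MeOH at 0 °C to the 4,8-diol F3 (C4 hydroxyl as in the target, C8 hydroxyl expected on the side of the C6–C7 bridge). The more accessible equatorial, allylic C4 hydroxyl is silylated with Et3SiCl and imidazole in CH2Cl2 at −20 °C to the C4 triethylsilyl ether F4. The hindered C8 carbinol is oxidised back with Dess–Martin periodinane (C13H13IO8) and NaHCO3 to the silyl-protected 8-ketone F5. Bu4NF/AcOH then removes both silyl groups, and the sequence comes back to the route at 14.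

3. Step 8. Once fluoride liberates the phenoxide, the β-hydroxy ketone may open by retro-aldol cleavage, or the C5–C6 bond may open through a p-quinone methide. The fallback sets out from 12 and changes the order of events so that the final compound never meets fluoride. The silyl ether is removed at the dione stage with KHF2 in MeOH at rt, a slightly acidic medium that forms no phenoxide, to give the phenol dione F6. F6 is reduced under the Luche conditions of step 7 at −78 °C, and the sequence comes back to the route at 14.

**Further compounds**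
F1 | step 6 | (1S,5R,6R,7S)-6-[4-(tert-butyldimethylsilyloxy)-3-methoxyphenyl]-3,4,4,5-tetramethoxy-7-methyl-1-(prop-2-en-1-yl)bicyclo[3.2.1]oct-2-en-8-one (enantiomer of 11, not isolated) | C=CC[C@]12C=C(OC)C(OC)(OC)[C@](OC)(C1=O)[C@@H](c1ccc(O[Si](C)(C)C(C)(C)C)c(OC)c1)[C@@H]2C
F2 | step 6 | (1S,5R,6R,7S)-6-[4-(tert-butyldimethylsilyloxy)-3-methoxyphenyl]-3,5-dimethoxy-7-methyl-1-(prop-2-en-1-yl)bicyclo[3.2.1]oct-2-ene-4,8-dione (enantiomer of 12) | C=CC[C@]12C=C(OC)C(=O)[C@](OC)(C1=O)[C@@H](c1ccc(O[Si](C)(C)C(C)(C)C)c(OC)c1)[C@@H]2C
F3 | step 7 | 8-hydroxy analogue of 13: 6-[4-(tert-butyldimethylsilyloxy)-3-methoxyphenyl]-3,5-dimethoxy-7-methyl-1-(prop-2-en-1-yl)bicyclo[3.2.1]oct-2-ene-4,8-diol, C4 as in 13, C8 hydroxyl on the side of the C6–C7 bridge | C=CC[C@@]12C=C(OC)[C@H](O)[C@@](OC)([C@@H]1O)[C@H](c1ccc(O[Si](C)(C)C(C)(C)C)c(OC)c1)[C@H]2C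
F4 | step 7 | C4 triethylsilyl ether of F3 | C=CC[C@@]12C=C(OC)[C@H](O[Si](CC)(CC)CC)[C@@](OC)([C@@H]1O)[C@H](c1ccc(O[Si](C)(C)C(C)(C)C)c(OC)c1)[C@H]2C
F5 | step 7 | C4 triethylsilyl ether of 13 | C=CC[C@@]12C=C(OC)[C@H](O[Si](CC)(CC)CC)[C@@](OC)(C1=O)[C@H](c1ccc(O[Si](C)(C)C(C)(C)C)c(OC)c1)[C@H]2C
F6 | step 8 | (1R,5S,6S,7R)-6-(4-hydroxy-3-methoxyphenyl)-3,5-dimethoxy-7-methyl-1-(prop-2-en-1-yl)bicyclo[3.2.1]oct-2-ene-4,8-dione | C=CC[C@@]12C=C(OC)C(=O)[C@@](OC)(C1=O)[C@H](c1ccc(O)c(OC)c1)[C@H]2C
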